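**Strategy**

The plan rests on cutting the trimethylcyclohexene (ring A; C1 carries the side chain, C2 the methyl group, C6 the gem-dimethyl group) across two opposite bonds, the tetrasubstituted C1=C2 alkene and the C4–C5 single bond. This leaves two three-carbon pieces, each a ketone with a reactive β-carbon: a neopentyl β-bromo ketone (C5–C6–C1, with a chloroethyl handle) and methyl vinyl ketone (C4–C3–C2). In one flask, zinc converts the first into a homoenolate that adds to the enone (C4–C5), and low-valent titanium then joins the two ketone carbons (C1=C2), which fixes the alkene position. A (Z)-alkenyl iodide and an enantioselectively made 2-vinylchroman complete the diene.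

Key step: step 3

Remark (assumption): in step 7 the (R,R)-ligand is assumed to give the (R)-chroman; if the facial sense is the opposite, the (S,S)-ligand is used with no other change.

**Route**

Step 1
Reactants: 1 3-bromo-2,2-dimethylpropanoic acid
Product: 2 3-bromo-2,2-dimethylpropanoyl chloride
Conditions: (COCl)2, DMF (cat.), CH2Cl2, 0 to 20 °C
Reagents that add atoms: oxalyl chloride, ClC(=O)C(=O)Cl
Why: Acyl substitution through the chloroiminium (Vilsmeier-type) catalyst should give the acid chloride, the neopentyl C–Br bond being inert to displacement.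

Step 2
Reactants: 2 3-bromo-2,2-dimethylpropanoyl chloride; 3 ethylene
Product: 4 1-bromo-5-chloro-2,2-dimethylpentan-3-one
Conditions: AlCl3, ethylene (1 atm), CH2Cl2, −20 to 0 °C
Reagents that add atoms: none
Why: Darzens–Nenitzescu (aliphatic Friedel–Crafts) acylation of ethylene, with chloride capture of the β-carbocation, should give the β-chloroethyl ketone; the low temperature is chosen to outrun loss of CO from the tertiary acylium ion.

Step 3
Reactants: 4 1-bromo-5-chloro-2,2-dimethylpentan-3-one; 5 methyl vinyl ketone (but-3-en-2-one)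
Product: 9 2-(2-chloroethyl)-1,3,3-trimethylcyclohex-1-ene, via zinc homoenolate 6 (not isolated), via silyl enol ether 7 (not isolated), via 1,6-diketone 8 (not isolated)
Conditions: Zn dust (1.5 equiv), LiCl, THF, 40 °C; CuBr·SMe2 (10 mol %), Me3SiCl, 5, −30 to 20 °C; MeOH (1.2 equiv); then THF (to 0.01 M), Zn dust (8 equiv), TiCl4 (4 equiv), 0 °C to reflux
Reagents that add atoms: none
Why: Zinc inserts into the neopentyl C–Br bond of 4 (the primary C–Cl bond is left alone) to give the β-zincio ketone 6, a ketone homoenolate in equilibrium with its zinc cyclopropanolate, which under monovalent copper catalysis adds 1,4 to 5 with Me3SiCl trapping as 7 and so forms the C4–C5 bond of ring A. Methanol then frees the 1,6-diketone 8, and low-valent titanium made in the same flask from TiCl4 and zinc joins its two carbonyl carbons through a titanium pinacolate that loses both oxygens to the metal, forming the C1=C2 double bond. The closest known reactions are the copper-catalysed conjugate addition of zinc homoenolates to enones and the intramolecular McMurry coupling of diketones to tetrasubstituted cycloalkenes. The ring is closed in the second event as a six-membered carbocycle by carbonyl–carbonyl coupling of a 1,6-diketone, the first bond being made between the two components. No stereocenter is formed; the step needs regiocontrol of the alkene and chemoselectivity, secured because the double bond can only arise between the two former carbonyl carbons (a dehydration could also place it at C2=C3 or exocyclic), because zinc discriminates bromide from chloride, and because copper with Me3SiCl enforces 1,4-addition while high dilution and the favourable six-ring closure suppress intermolecular coupling.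

Step 4
Reactants: 9 2-(2-chloroethyl)-1,3,3-trimethylcyclohex-1-ene; 10 propyne
Product: 13 2-[(3Z)-4-iodo-3-methylbut-3-en-1-yl]-1,3,3-trimethylcyclohex-1-ene, via Grignard reagent 11 (not isolated), via alkenylcopper 12 (not isolated)
Conditions: Mg, Et2O, reflux; CuBr·SMe2, Et2O/Me2S, −45 °C; propyne, −25 °C; I2 (1 equiv), −50 to 0 °C
Reagents that add atoms: iodine, [I][I]
Why: Normant carbocupration: the alkylcopper adds syn across propyne with copper on the terminal carbon, so the ring-bearing chain and the metal are cis, and iodinolysis with retention should give the (Z)-trisubstituted alkenyl iodide.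

Step 5
Reactants: 14 4-[(tert-butyldimethylsilyl)oxy]phenol
Product: 15 2-bromo-4-[(tert-butyldimethylsilyl)oxy]phenol
Conditions: NBS, i-Pr2NH (cat.), CH2Cl2, 0 °C
Reagents that add atoms: N-bromosuccinimide, BrN1C(=O)CCC1=O
Why: Electrophilic aromatic bromination should occur ortho to the free hydroxyl, the stronger donor, whose para position is occupied by the silyloxy group.

Step 6
Reactants: 15 2-bromo-4-[(tert-butyldimethylsilyl)oxy]phenol; 16 (3E)-3-methylpenta-1,3-diene
Product: 18 4-[(tert-butyldimethylsilyl)oxy]-2-[(3E)-3-methylpent-3-en-1-yl]phenol, via B-alkyl-9-BBN 17 (not isolated)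
Conditions: 16, 9-BBN, THF, 0 to 20 °C; then 15, PdCl2(dppf) (5 mol %), K3PO4, DMF/THF/H2O, 50 °C
Reagents that add atoms: none
Why: Anti-Markovnikov hydroboration of the monosubstituted alkene of the diene by 9-BBN, then B-alkyl Suzuki–Miyaura coupling with the aryl bromide; the (E)-trisubstituted alkene is carried over unchanged from 16.

Step 7
Reactants: 18 4-[(tert-butyldimethylsilyl)oxy]-2-[(3E)-3-methylpent-3-en-1-yl]phenol
Product: 19 tert-butyl{[(2R)-2-ethenyl-2-methyl-3,4-dihydro-2H-chromen-6-yl]oxy}dimethylsilane
Conditions: Pd(OCOCF3)2 (10 mol %), (R,R)-Bn-BOXAX [2,2'-bis(4-benzyl-4,5-dihydrooxazol-2-yl)-1,1'-binaphthyl] (20 mol %), p-benzoquinone (4 equiv), MeOH, 40 °C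
Reagents that add atoms: none
Why: Enantioselective Wacker-type oxidative cyclization: 6-exo oxypalladation of the trisubstituted alkene by the phenol and β-hydride elimination towards the methyl group give the vinyl group, and the quaternary C2 stereocenter is set by the chiral bis(oxazoline) ligand on divalent palladium, which selects the alkene face.

Step 8
Reactants: 19 tert-butyl{[(2R)-2-ethenyl-2-methyl-3,4-dihydro-2H-chromen-6-yl]oxy}dimethylsilane; 20 4,4,5,5-tetramethyl-2-vinyl-1,3,2-dioxaborolane
Product: 21 tert-butyldimethyl{[(2R)-2-methyl-2-[(E)-2-(4,4,5,5-tetramethyl-1,3,2-dioxaborolan-2-yl)ethenyl]-3,4-dihydro-2H-chromen-6-yl]oxy}silane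
Conditions: 20 (3 equiv), second-generation Grubbs catalyst RuCl2(=CHPh)(H2IMes)(PCy3) (5 mol %), CH2Cl2, 40 °C
Reagents that add atoms: none
Why: Olefin cross-metathesis with excess vinylboronate (ethylene is lost) should give the (E)-alkenylboronate, favoured by the bulk of both alkene substituents; the C2 stereocenter is not touched.

Step 9
Reactants: 21 the (E)-alkenylboronate of step 8; 13 2-[(3Z)-4-iodo-3-methylbut-3-en-1-yl]-1,3,3-trimethylcyclohex-1-ene
Product: 22 tert-butyldimethyl{[(2R)-2-methyl-2-[(1E,3Z)-4-methyl-6-(2,6,6-trimethylcyclohex-1-en-1-yl)hexa-1,3-dien-1-yl]-3,4-dihydro-2H-chromen-6-yl]oxy}silane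
Conditions: PdCl2(dppf) (5 mol %), K3PO4, THF/H2O (10:1), 45 °C, degassed, dark
Reagents that add atoms: none
Why: Suzuki–Miyaura alkenyl–alkenyl coupling is stereoretentive at both partners, so the (1E,3Z)-diene follows from the geometries of 21 and 13; the stereocenter is not involved.

Step 10
Reactants: 22 the silyl ether of step 9
Product: 23 (2R)-2-methyl-2-[(1E,3Z)-4-methyl-6-(2,6,6-trimethylcyclohex-1-en-1-yl)hexa-1,3-dien-1-yl]-3,4-dihydro-2H-chromen-6-ol
Conditions: Bu4NF, THF, 0 °C; aqueous NH4Cl
Reagents that add atoms: none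
Why: Fluoride cleavage of the aryl silyl ether (Si–F bond formation) under non-acidic conditions should leave the diene geometry and the stereocenter untouched.

**Compound list**

1 | 3-bromo-2,2-dimethylpropanoic acid | OC(=O)C(C)(C)CBr | starting material
2 | 3-bromo-2,2-dimethylpropanoyl chloride | ClC(=O)C(C)(C)CBr | intermediate
3 | ethylene | C=C | starting material
4 | 1-bromo-5-chloro-2,2-dimethylpentan-3-one | BrCC(C)(C)C(=O)CCCl | intermediate
5 | methyl vinyl ketone (but-3-en-2-one) | CC(=O)C=C | starting material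
6 | bromo(5-chloro-2,2-dimethyl-3-oxopentyl)zinc (zinc homoenolate) | ClCCC(=O)C(C)(C)C[Zn]Br | intermediate
7 | 9-chloro-6,6-dimethyl-2-[(trimethylsilyl)oxy]non-2-en-7-one | CC(O[Si](C)(C)C)=CCCC(C)(C)C(=O)CCCl | intermediate
8 | 1-chloro-4,4-dimethylnonane-3,8-dione | ClCCC(=O)C(C)(C)CCCC(C)=O | intermediate
9 | 2-(2-chloroethyl)-1,3,3-trimethylcyclohex-1-ene | CC1=C(CCCl)C(C)(C)CCC1 | intermediate
10 | propyne | CC#C | starting material
11 | [2-(2,6,6-trimethylcyclohex-1-en-1-yl)ethyl]magnesium chloride | CC1=C(CC[Mg]Cl)C(C)(C)CCC1 | intermediate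
12 | [(1Z)-2-methyl-4-(2,6,6-trimethylcyclohex-1-en-1-yl)but-1-en-1-yl]copper (magnesium halide complex) | CC1=C(CC/C(C)=C\[Cu])C(C)(C)CCC1 | intermediate
13 | 2-[(3Z)-4-iodo-3-methylbut-3-en-1-yl]-1,3,3-trimethylcyclohex-1-ene | CC1=C(CC/C(C)=C\I)C(C)(C)CCC1 | intermediate
14 | 4-[(tert-butyldimethylsilyl)oxy]phenol | Oc1ccc(O[Si](C)(C)C(C)(C)C)cc1 | starting material
15 | 2-bromo-4-[(tert-butyldimethylsilyl)oxy]phenol | Oc1ccc(O[Si](C)(C)C(C)(C)C)cc1Br | intermediate
16 | (3E)-3-methylpenta-1,3-diene | C/C=C(\C)C=C | starting material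
17 | 9-[(3E)-3-methylpent-3-en-1-yl]-9-borabicyclo[3.3.1]nonane | C/C=C(\C)CCB1C2CCCC1CCC2 | intermediate
18 | 4-[(tert-butyldimethylsilyl)oxy]-2-[(3E)-3-methylpent-3-en-1-yl]phenol | C/C=C(\C)CCc1cc(O[Si](C)(C)C(C)(C)C)ccc1O | intermediate
19 | tert-butyl{[(2R)-2-ethenyl-2-methyl-3,4-dihydro-2H-chromen-6-yl]oxy}dimethylsilane | C=C[C@@]1(C)CCc2cc(O[Si](C)(C)C(C)(C)C)ccc2O1 | intermediate
20 | 4,4,5,5-tetramethyl-2-vinyl-1,3,2-dioxaborolane | C=CB1OC(C)(C)C(C)(C)O1 | starting material
21 | tert-butyldimethyl{[(2R)-2-methyl-2-[(E)-2-(4,4,5,5-tetramethyl-1,3,2-dioxaborolan-2-yl)ethenyl]-3,4-dihydro-2H-chromen-6-yl]oxy}silane | CC1(C)OB(/C=C/[C@@]2(C)CCc3cc(O[Si](C)(C)C(C)(C)C)ccc3O2)OC1(C)C | intermediate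
22 | tert-butyldimethyl{[(2R)-2-methyl-2-[(1E,3Z)-4-methyl-6-(2,6,6-trimethylcyclohex-1-en-1-yl)hexa-1,3-dien-1-yl]-3,4-dihydro-2H-chromen-6-yl]oxy}silane | CC1=C(CC/C(C)=C\C=C\[C@@]2(C)CCc3cc(O[Si](C)(C)C(C)(C)C)ccc3O2)C(C)(C)CCC1 | intermediate
23 | (2R)-2-methyl-2-[(1E,3Z)-4-methyl-6-(2,6,6-trimethylcyclohex-1-en-1-yl)hexa-1,3-dien-1-yl]-3,4-dihydro-2H-chromen-6-ol | CC1=C(CC/C(C)=C\C=C\[C@@]2(C)CCc3cc(O)ccc3O2)C(C)(C)CCC1 | target

**Step count and risks**

Total step count: 10. Longest linear sequence: 6 steps (1, 2, 3, 4, 9, 10; the chroman branch 5, 6, 7, 8, 9, 10 is equally long).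

Steps most likely to fail:

Step 3. The carbonyl coupling may stall at the titanium pinacolate, the ketyl may displace the β-chloride, or the β-chloro ketone may lose HCl before it couples. The fallback sets out from 7 and comes back at 9, and replaces the reductive coupling by an alkenylmetal addition. The silyl enol ether 7 is isolated after the conjugate addition and converted regiospecifically (CsF, PhNTf2, DME) into 9-chloro-6,6-dimethyl-7-oxonon-2-en-2-yl trifluoromethanesulfonate F1. An intramolecular Nozaki–Hiyama–Kishi reaction (CrCl2, NiCl2 cat., DMF) should add the alkenyl carbon to the hindered ketone and give 1-(2-chloroethyl)-2,6,6-trimethylcyclohex-2-en-1-ol F2. Ionic reduction (Et3SiH, BF3·OEt2, CH2Cl2, −78 °C) should deliver hydride to the less hindered CH end of the allyl cation and so place the double bond between the two fully substituted carbons, giving 9.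

Step 8. Metathesis at an alkene next to a quaternary carbon may be sluggish and lose out to homodimerization of the boronate. The fallback sets out from 19 and comes back at 22, and reverses the polarity of the diene coupling. Oxidative cleavage of the vinyl group (OsO4 cat., NaIO4, 2,6-lutidine, dioxane/H2O) should give (2R)-6-[(tert-butyldimethylsilyl)oxy]-2-methyl-3,4-dihydro-2H-chromene-2-carbaldehyde F6. Takai olefination (CrCl2, CHI3, THF) should give tert-butyl{[(2R)-2-[(E)-2-iodoethenyl]-2-methyl-3,4-dihydro-2H-chromen-6-yl]oxy}dimethylsilane F7. The alkenylcopper 12 of step 4, taken before iodination and transmetalated with ZnBr2, is then coupled with F7 under Pd(PPh3)4 (Negishi coupling with retention) to give 22.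

Step 7. Facial selectivity in the oxypalladation may be incomplete, or the alkene may isomerize before cyclization. The fallback sets out from 15 and comes back at 19, and sets the stereocenter by asymmetric allylic alkylation instead. Purchased (2E)-3-methylpent-2-en-4-yn-1-ol is semihydrogenated (H2, Pd/CaCO3 poisoned with Pb(OAc)2, quinoline) to (2E)-3-methylpenta-2,4-dien-1-ol F3. Hydroboration with 9-BBN (2 equiv) and B-alkyl Suzuki coupling with 15 should give 4-[(tert-butyldimethylsilyl)oxy]-2-[(3E)-5-hydroxy-3-methylpent-3-en-1-yl]phenol F4. Selective acylation of the primary allylic alcohol (ClCO2Me, pyridine, −20 °C) should give (2E)-5-{5-[(tert-butyldimethylsilyl)oxy]-2-hydroxyphenyl}-3-methylpent-2-en-1-yl methyl carbonate F5. Cyclization with Pd2(dba)3·CHCl3 and the enantiomer of N,N'-(cyclohexane-1,2-diyl)bis[2-(diphenylphosphino)benzamide] that delivers the (R) product (AcOH, CH2Cl2) should give 19 through attack of the phenol on the π-allyl complex of divalent palladium.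

Further compounds
F1 | step 3 | 9-chloro-6,6-dimethyl-7-oxonon-2-en-2-yl trifluoromethanesulfonate | CC(OS(=O)(=O)C(F)(F)F)=CCCC(C)(C)C(=O)CCCl
F2 | step 3 | 1-(2-chloroethyl)-2,6,6-trimethylcyclohex-2-en-1-ol (racemic) | CC1=CCCC(C)(C)C1(O)CCCl
F3 | step 7 | (2E)-3-methylpenta-2,4-dien-1-ol | OC/C=C(\C)C=C
F4 | step 7 | 4-[(tert-butyldimethylsilyl)oxy]-2-[(3E)-5-hydroxy-3-methylpent-3-en-1-yl]phenol | OC/C=C(\C)CCc1cc(O[Si](C)(C)C(C)(C)C)ccc1O
F5 | step 7 | (2E)-5-{5-[(tert-butyldimethylsilyl)oxy]-2-hydroxyphenyl}-3-methylpent-2-en-1-yl methyl carbonate | COC(=O)OC/C=C(\C)CCc1cc(O[Si](C)(C)C(C)(C)C)ccc1O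
F6 | step 8 | (2R)-6-[(tert-butyldimethylsilyl)oxy]-2-methyl-3,4-dihydro-2H-chromene-2-carbaldehyde | O=C[C@@]1(C)CCc2cc(O[Si](C)(C)C(C)(C)C)ccc2O1
F7 | step 8 | tert-butyl{[(2R)-2-[(E)-2-iodoethenyl]-2-methyl-3,4-dihydro-2H-chromen-6-yl]oxy}dimethylsilane | I/C=C/[C@@]1(C)CCc2cc(O[Si](C)(C)C(C)(C)C)ccc2O1
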